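**Plan**

Numbering follows the naphthoquinone: C1(=O), C2(OH), C3(side chain), C4(=O), C4a, C5–C8 (ring A), C8a. Benzene carbons C1–C6 of the early intermediates become C1–C4, C4a and C8a.
Retrosynthesis: the hydroxyquinone of ring B goes back to a MOM-masked 1,2,4-triol. Ring A is then cut at C8–C8a (electrocyclic) and C4a–C5 (carbonyl addition), and the side chain at C3–CH2.
Enabling feature: ring A carries oxygen on C5, C6 and C8 and hydrogen on C7. This O/OMe/H/O sequence is that of the four ring carbons of 3-methoxycyclobutenedione, so C5–C8 can arrive as one four-carbon block and the trioxygenated ring can be annulated last.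
Forward: ring B comes from benzene-1,2,4-triol. The chain is attached at C3 by lithiation and epoxide opening, C4a is brominated and joined to C5 of the dione, and ring A closes thermally. Methylation, silyl-to-acetate exchange and unmasking/oxidation of ring B follow.
Stereochemistry: the single (S) carbinol centre comes from (S)-propylene oxide, and its C–O bond is never broken.

Key step: step 7

Remark on the chemistry: the carbinol carbon of the cyclobutenone adduct and the ring-fusion carbon of the transient dienone should form as epimer mixtures. Both become sp2 in the key step, so they are drawn without configuration.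

**Step 1**
Reactants: 1 benzene-1,2,4-triol
Product: 2 1,2,4-tris(methoxymethoxy)benzene
Conditions: MOMCl, i-Pr2NEt, CH2Cl2/DMF, 0 °C to rt, argon
Reagents that add atoms: chloromethyl methyl ether (MOMCl), COCCl
Why: Williamson-type O-alkylation of all three phenols under argon (the triol autoxidises in base) installs acetal ethers that later direct lithiation and leave under acid.

**Step 2**
Reactants: 2 1,2,4-tris(methoxymethoxy)benzene; 3 (S)-propylene oxide
Product: 5 (S)-1-[2,3,6-tris(methoxymethoxy)phenyl]propan-2-ol, via aryllithium 4 (not isolated)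
Conditions: n-BuLi, THF, 0 °C; then 3, BF3·OEt2, −78 °C; aq NH4Cl
Reagents that add atoms: n-butyllithium, [Li]CCCC (supplies the lithium of 4 only)
Why: Directed ortho-metalation removes the C3 proton, the only one flanked by two chelating MOM ethers, and the BF3-activated epoxide is opened in SN2 fashion at its CH2 carbon, so the stereocentre of 3 is carried over unchanged as (S).

**Step 3**
Reactants: 5 (S)-1-[2,3,6-tris(methoxymethoxy)phenyl]propan-2-ol
Product: 6 (S)-tert-butyldimethyl{1-[2,3,6-tris(methoxymethoxy)phenyl]propan-2-yloxy}silane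
Conditions: TBSCl, imidazole, DMF, rt
Reagents that add atoms: tert-butyldimethylsilyl chloride (TBSCl), CC(C)(C)[Si](C)(C)Cl
Why: Imidazole-promoted O-silylation masks the only acidic proton before the second organolithium step and does not touch the C–O stereocentre.

**Step 4**
Reactants: 6 (S)-tert-butyldimethyl{1-[2,3,6-tris(methoxymethoxy)phenyl]propan-2-yloxy}silane
Product: 7 (S)-{1-[3-bromo-2,5,6-tris(methoxymethoxy)phenyl]propan-2-yloxy}(tert-butyl)dimethylsilane
Conditions: NBS, MeCN, 0 °C, dark
Reagents that add atoms: N-bromosuccinimide (NBS), O=C1CCC(=O)N1Br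
Why: Electrophilic aromatic bromination should go to benzene C5 (the future C4a), which is ortho to the C4 ether and para to the C2 ether, rather than to C6, which is activated by one oxygen only, and neutral NBS leaves acetals and silyl ether intact.

**Step 5**
Reactants: 8 dimethyl squarate
Product: 10 3-methoxycyclobut-3-ene-1,2-dione, via carbinol 9 (not isolated)
Conditions: LiAlH(Ot-Bu)3, THF, −78 °C; then 2 M aq HCl, CH2Cl2, rt
Reagents that add atoms: water, O (oxygen of the new carbonyl)
Why: The bulky hydride performs a single 1,2-reduction to carbinol 9, and acid then triggers the usual squarate 1,3-carbonyl transposition (loss of the hydroxyl, hydration of the methoxy-stabilised cation, expulsion of methanol) that converts squarate 1,2-adducts into 3-alkoxy-4-substituted cyclobutenediones, here with hydrogen as the 4-substituent.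

**Step 6**
Reactants: 7 (S)-{1-[3-bromo-2,5,6-tris(methoxymethoxy)phenyl]propan-2-yloxy}(tert-butyl)dimethylsilane; 10 3-methoxycyclobut-3-ene-1,2-dione
Product: 12 4-hydroxy-3-methoxy-4-{3-[(S)-2-(tert-butyldimethylsilyloxy)propyl]-2,4,5-tris(methoxymethoxy)phenyl}cyclobut-2-en-1-one, via aryllithium 11 (not isolated)
Conditions: n-BuLi, THF, −78 °C; cannulation into 10, THF, −78 °C; aq NH4Cl
Reagents that add atoms: n-butyllithium, [Li]CCCC (supplies the lithium of 11 only)
Why: Bromine–lithium exchange followed by 1,2-carbonyl addition: the carbonyl of 10 next to the CH carbon is the deactivated end of a vinylogous ester, so the hard aryllithium should attack the ketone-like carbonyl next to the methoxy-bearing carbon, forming C4a–C5 and placing OMe on the future C6.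

**Step 7**
Reactants: 12 4-hydroxy-3-methoxy-4-{3-[(S)-2-(tert-butyldimethylsilyloxy)propyl]-2,4,5-tris(methoxymethoxy)phenyl}cyclobut-2-en-1-one
Product: 15 3-[(S)-2-(tert-butyldimethylsilyloxy)propyl]-6-methoxy-1,2,4-tris(methoxymethoxy)naphthalene-5,8-diol, via dienylketene 13 (not isolated), via ring-fused dienone 14 (not isolated)
Conditions: degassed p-xylene, 138 °C, argon; crude product carried on under argon
Reagents that add atoms: none
Why: Heat cleaves the C(=O)–C(OH)Ar bond of 12 in a conrotatory 4π electrocyclic ring opening in which the donor hydroxyl turns outward (torquoselectivity), so that in dienylketene 13 the aryl group lies cis to the ketene arm. The ketene carbon (C8) then bonds to the unsubstituted ortho carbon of the arene (C8a) in a thermal disrotatory 6π electrocyclisation, which closes the six-membered carbocyclic ring A as dienone 14, and a proton shift from C8a to oxygen restores aromaticity to give hydroquinone 15. The closest known reaction type is the Moore rearrangement of 4-aryl-4-hydroxycyclobutenones to 1,4-naphthalenediols. No stereocentre is created that survives: the carbinol carbon of 12 and C8a of 14 both become sp2, and the remote (S) centre of the side chain takes no part. Site selectivity in the closure is secured by the substrate, because the second ortho position (C4) carries a MOM ether and cannot re-aromatise by proton loss, while the C6-OMe/C7-H order was already fixed in step 6. Oxygen-free, neutral heating keeps the electron-rich product at the hydroquinone level and leaves the MOM acetals and the silyl ether untouched.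

**Step 8**
Reactants: 15 3-[(S)-2-(tert-butyldimethylsilyloxy)propyl]-6-methoxy-1,2,4-tris(methoxymethoxy)naphthalene-5,8-diol
Product: 16 3-[(S)-2-(tert-butyldimethylsilyloxy)propyl]-5,6,8-trimethoxy-1,2,4-tris(methoxymethoxy)naphthalene
Conditions: MeI, K2CO3, degassed DMF, rt to 40 °C, argon
Reagents that add atoms: iodomethane (MeI), CI
Why: Williamson O-methylation of the two peri phenols fixes ring A as its trimethyl ether while ring B stays acetal-protected, with oxygen excluded because the hydroquinone anions autoxidise readily.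

**Step 9**
Reactants: 16 3-[(S)-2-(tert-butyldimethylsilyloxy)propyl]-5,6,8-trimethoxy-1,2,4-tris(methoxymethoxy)naphthalene
Product: 17 3-[(S)-2-hydroxypropyl]-5,6,8-trimethoxy-1,2,4-tris(methoxymethoxy)naphthalene
Conditions: TBAF, THF, rt
Reagents that add atoms: none
Why: Fluoride-driven desilylation (strong Si–F bond) frees the secondary alcohol without touching the MOM or methyl ethers or the C–O stereocentre.

**Step 10**
Reactants: 17 3-[(S)-2-hydroxypropyl]-5,6,8-trimethoxy-1,2,4-tris(methoxymethoxy)naphthalene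
Product: 18 3-[(S)-2-acetoxypropyl]-5,6,8-trimethoxy-1,2,4-tris(methoxymethoxy)naphthalene
Conditions: Ac2O, pyridine, DMAP (cat.), CH2Cl2, rt
Reagents that add atoms: acetic anhydride (Ac2O), CC(=O)OC(C)=O
Why: DMAP-catalysed acyl transfer esterifies the only free hydroxyl at oxygen, so the (S) configuration is retained.

**Step 11**
Reactants: 18 3-[(S)-2-acetoxypropyl]-5,6,8-trimethoxy-1,2,4-tris(methoxymethoxy)naphthalene
Product: 20 2-hydroxy-3-[(S)-2-acetoxypropyl]-5,6,8-trimethoxy-1,4-naphthoquinone (CNP0321270.1), via naphthalenetriol 19 (not isolated)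
Conditions: TFA, CH2Cl2, 0 °C to rt; H2O work-up; air, EtOAc, rt
Reagents that add atoms: none
Why: Anhydrous acidolysis cleaves the three aryl MOM acetals through the methoxymethyl cation while the ester, which needs an external nucleophile to break, survives, and the freed 1,2,4-naphthalenetriol autoxidises in air to the 2-hydroxy-1,4-quinone, ring A being locked as methyl ethers.

**Compound list**

1 | benzene-1,2,4-triol | Oc1ccc(O)c(O)c1 | starting material
2 | 1,2,4-tris(methoxymethoxy)benzene | COCOc1ccc(OCOC)c(OCOC)c1 | intermediate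
3 | (S)-propylene oxide | C[C@H]1CO1 | starting material
4 | 2,3,6-tris(methoxymethoxy)phenyllithium | [Li]c1c(OCOC)ccc(OCOC)c1OCOC | intermediate
5 | (S)-1-[2,3,6-tris(methoxymethoxy)phenyl]propan-2-ol | COCOc1ccc(OCOC)c(C[C@H](C)O)c1OCOC | intermediate
6 | (S)-tert-butyldimethyl{1-[2,3,6-tris(methoxymethoxy)phenyl]propan-2-yloxy}silane | COCOc1ccc(OCOC)c(C[C@H](C)O[Si](C)(C)C(C)(C)C)c1OCOC | intermediate
7 | (S)-{1-[3-bromo-2,5,6-tris(methoxymethoxy)phenyl]propan-2-yloxy}(tert-butyl)dimethylsilane | COCOc1cc(Br)c(OCOC)c(C[C@H](C)O[Si](C)(C)C(C)(C)C)c1OCOC | intermediate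
8 | dimethyl squarate (3,4-dimethoxycyclobut-3-ene-1,2-dione) | COC1=C(OC)C(=O)C1=O | starting material
9 | 4-hydroxy-2,3-dimethoxycyclobut-2-en-1-one | COC1=C(OC)C(=O)C1O | intermediate
10 | 3-methoxycyclobut-3-ene-1,2-dione | COC1=CC(=O)C1=O | intermediate
11 | 3-[(S)-2-(tert-butyldimethylsilyloxy)propyl]-2,4,5-tris(methoxymethoxy)phenyllithium | [Li]c1cc(OCOC)c(OCOC)c(C[C@H](C)O[Si](C)(C)C(C)(C)C)c1OCOC | intermediate
12 | 4-hydroxy-3-methoxy-4-{3-[(S)-2-(tert-butyldimethylsilyloxy)propyl]-2,4,5-tris(methoxymethoxy)phenyl}cyclobut-2-en-1-one (carbinol epimers) | O=C1C=C(OC)C1(O)c1cc(OCOC)c(OCOC)c(C[C@H](C)O[Si](C)(C)C(C)(C)C)c1OCOC | intermediate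
13 | (Z)-4-aryl-4-hydroxy-3-methoxybuta-1,3-dien-1-one (dienylketene, aryl as in 12, aryl cis to the ketene arm) | O=C=C/C(OC)=C(/O)c1cc(OCOC)c(OCOC)c(C[C@H](C)O[Si](C)(C)C(C)(C)C)c1OCOC | intermediate
14 | 8a-H ring-fused dienone (C8 ketone, C5 enol, C8a sp3), keto tautomer of 15 | O=C1C=C(OC)C(O)=C2C(OCOC)=C(C[C@H](C)O[Si](C)(C)C(C)(C)C)C(OCOC)=C(OCOC)C12 | intermediate
15 | 3-[(S)-2-(tert-butyldimethylsilyloxy)propyl]-6-methoxy-1,2,4-tris(methoxymethoxy)naphthalene-5,8-diol | COCOc1c(OCOC)c(C[C@H](C)O[Si](C)(C)C(C)(C)C)c(OCOC)c2c(O)c(OC)cc(O)c12 | intermediate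
16 | 3-[(S)-2-(tert-butyldimethylsilyloxy)propyl]-5,6,8-trimethoxy-1,2,4-tris(methoxymethoxy)naphthalene | COCOc1c(OCOC)c(C[C@H](C)O[Si](C)(C)C(C)(C)C)c(OCOC)c2c(OC)c(OC)cc(OC)c12 | intermediate
17 | 3-[(S)-2-hydroxypropyl]-5,6,8-trimethoxy-1,2,4-tris(methoxymethoxy)naphthalene | COCOc1c(OCOC)c(C[C@H](C)O)c(OCOC)c2c(OC)c(OC)cc(OC)c12 | intermediate
18 | 3-[(S)-2-acetoxypropyl]-5,6,8-trimethoxy-1,2,4-tris(methoxymethoxy)naphthalene | COCOc1c(OCOC)c(C[C@H](C)OC(C)=O)c(OCOC)c2c(OC)c(OC)cc(OC)c12 | intermediate
19 | 3-[(S)-2-acetoxypropyl]-5,6,8-trimethoxynaphthalene-1,2,4-triol | Oc1c(O)c(C[C@H](C)OC(C)=O)c(O)c2c(OC)c(OC)cc(OC)c12 | intermediate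
20 | 2-hydroxy-3-[(S)-2-acetoxypropyl]-5,6,8-trimethoxy-1,4-naphthoquinone (CNP0321270.1) | COc1cc(OC)c2c(c1OC)C(=O)C(C[C@H](C)OC(C)=O)=C(O)C2=O | target

**Step count**

Total step count: 11.
Longest linear sequence: 10 (steps 1–4 and 6–11). Step 5 is a one-step side branch.

**Steps most likely to fail**

**Step 6.** Proton abstraction from the unsubstituted ring carbon of 10, conjugate attack at that carbon, or attack at the vinylogous-ester carbonyl could erode the 1,2-addition.

- The fallback sets out from 7 and 10 and comes back at 15. It keeps carbanions away from the dione by working one oxidation level lower.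
- LiAlH(Ot-Bu)3 reduction of the ketone-like carbonyl of 10 should give 4-hydroxy-3-methoxycyclobut-2-en-1-one F1. An Appel reaction (PPh3, CCl4) should then give 4-chloro-3-methoxycyclobut-2-en-1-one F2.
- Bromide 7 is converted through 11 (n-BuLi, then Bu3SnCl) into tributyl{3-[(S)-2-(tert-butyldimethylsilyloxy)propyl]-2,4,5-tris(methoxymethoxy)phenyl}stannane F3.
- Stille coupling of F2 with F3 (Pd2(dba)3, tri(2-furyl)phosphine, dioxane, 50 to 100 °C) should give 3-methoxy-4-{3-[(S)-2-(tert-butyldimethylsilyloxy)propyl]-2,4,5-tris(methoxymethoxy)phenyl}cyclobut-2-en-1-one F4.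
- F4 undergoes the same 4π opening and 6π closure onto C8a in the flask. The product is 3-[(S)-2-(tert-butyldimethylsilyloxy)propyl]-6-methoxy-1,2,4-tris(methoxymethoxy)naphthalen-8-ol F5, which still lacks the C5 oxygen.
- Teuber oxidation with (KSO3)2NO introduces that oxygen para to the hydroxyl and gives 3-[(S)-2-(tert-butyldimethylsilyloxy)propyl]-6-methoxy-1,2,4-tris(methoxymethoxy)naphthalene-5,8-dione F6.
- Na2S2O4 reduction of F6 returns to 15.

**Step 11.** The acetate could be lost or could migrate onto a freed phenol, and the liberated methoxymethyl cation could be captured in Friedel–Crafts fashion at the nucleophilic C7.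

- The fallback sets out from 16 and comes back at 20. It installs the acetate only after all acid chemistry is over.
- HCl in MeOH at rt strips the silyl ether and the three MOM groups in one operation. Methanol intercepts the methoxymethyl cation before it can reach C7.
- The freed 3-[(S)-2-hydroxypropyl]-5,6,8-trimethoxynaphthalene-1,2,4-triol F7 autoxidises in air to 2-hydroxy-3-[(S)-2-hydroxypropyl]-5,6,8-trimethoxy-1,4-naphthoquinone F8.
- Ac2O/pyridine acetylates both hydroxyls to give 2-acetoxy-3-[(S)-2-acetoxypropyl]-5,6,8-trimethoxy-1,4-naphthoquinone F9.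
- The quinonyl acetate of F9 is a vinylogous mixed anhydride. It is hydrolysed selectively (aq NaHCO3, THF, 0 °C) to give 20.

**Step 8.** The electron-rich hydroquinone and its anions could autoxidise to the 5,8-quinone during handling and basic alkylation, and the hydrogen-bonded peri hydroxyls could be alkylated incompletely.

- The fallback sets out from 7 and 10 and comes back at 16. It never exposes a free hydroquinone.
- The addition mixture of 11 and 10 is quenched with MeOTf instead of NH4Cl. This should give 3,4-dimethoxy-4-{3-[(S)-2-(tert-butyldimethylsilyloxy)propyl]-2,4,5-tris(methoxymethoxy)phenyl}cyclobut-2-en-1-one F10.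
- The methoxy group of F10 also rotates outward, so thermolysis in p-xylene forms the same C8–C8a bond. The product is the oxidation-resistant 3-[(S)-2-(tert-butyldimethylsilyloxy)propyl]-5,6-dimethoxy-1,2,4-tris(methoxymethoxy)naphthalen-8-ol F11.
- A single methylation of F11 (MeI, K2CO3, DMF) gives 16.

**Further compounds**

F1 | step 6 | 4-hydroxy-3-methoxycyclobut-2-en-1-one | COC1=CC(=O)C1O
F2 | step 6 | 4-chloro-3-methoxycyclobut-2-en-1-one | COC1=CC(=O)C1Cl
F3 | step 6 | tributyl{3-[(S)-2-(tert-butyldimethylsilyloxy)propyl]-2,4,5-tris(methoxymethoxy)phenyl}stannane | CCCC[Sn](CCCC)(CCCC)c1cc(OCOC)c(OCOC)c(C[C@H](C)O[Si](C)(C)C(C)(C)C)c1OCOC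
F4 | step 6 | 3-methoxy-4-{3-[(S)-2-(tert-butyldimethylsilyloxy)propyl]-2,4,5-tris(methoxymethoxy)phenyl}cyclobut-2-en-1-one | O=C1C=C(OC)C1c1cc(OCOC)c(OCOC)c(C[C@H](C)O[Si](C)(C)C(C)(C)C)c1OCOC
F5 | step 6 | 3-[(S)-2-(tert-butyldimethylsilyloxy)propyl]-6-methoxy-1,2,4-tris(methoxymethoxy)naphthalen-8-ol | COCOc1c(OCOC)c(C[C@H](C)O[Si](C)(C)C(C)(C)C)c(OCOC)c2cc(OC)cc(O)c12
F6 | step 6 | 3-[(S)-2-(tert-butyldimethylsilyloxy)propyl]-6-methoxy-1,2,4-tris(methoxymethoxy)naphthalene-5,8-dione | COCOc1c(OCOC)c(C[C@H](C)O[Si](C)(C)C(C)(C)C)c(OCOC)c2c1C(=O)C=C(OC)C2=O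
F7 | step 11 | 3-[(S)-2-hydroxypropyl]-5,6,8-trimethoxynaphthalene-1,2,4-triol | Oc1c(O)c(C[C@H](C)O)c(O)c2c(OC)c(OC)cc(OC)c12
F8 | step 11 | 2-hydroxy-3-[(S)-2-hydroxypropyl]-5,6,8-trimethoxy-1,4-naphthoquinone | COc1cc(OC)c2c(c1OC)C(=O)C(C[C@H](C)O)=C(O)C2=O
F9 | step 11 | 2-acetoxy-3-[(S)-2-acetoxypropyl]-5,6,8-trimethoxy-1,4-naphthoquinone | COc1cc(OC)c2c(c1OC)C(=O)C(C[C@H](C)OC(C)=O)=C(OC(C)=O)C2=O
F10 | step 8 | 3,4-dimethoxy-4-{3-[(S)-2-(tert-butyldimethylsilyloxy)propyl]-2,4,5-tris(methoxymethoxy)phenyl}cyclobut-2-en-1-one | O=C1C=C(OC)C1(OC)c1cc(OCOC)c(OCOC)c(C[C@H](C)O[Si](C)(C)C(C)(C)C)c1OCOC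
F11 | step 8 | 3-[(S)-2-(tert-butyldimethylsilyloxy)propyl]-5,6-dimethoxy-1,2,4-tris(methoxymethoxy)naphthalen-8-ol | COCOc1c(OCOC)c(C[C@H](C)O[Si](C)(C)C(C)(C)C)c(OCOC)c2c(OC)c(OC)cc(O)c12
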